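**Strategy.** Apart from two identical carbinol carbons, C3 and C3', each flanked by CH2 groups in a 1,1,5-trimethylcyclohex-5-ene (β) ring, the target is an achiral C40 hydrocarbon. Both C–O bonds are therefore disconnected last: a carotenoid β-ring 3-hydroxylase (non-heme diiron monooxygenase) should convert the unactivated C3–H and C3'–H methylene bonds of 7,8-didehydro-7',8'-dihydro-β,β-carotene into the (3R)- and (3'R)-alcohols in one operation. That precursor needs neither chiral building blocks nor protecting groups and is assembled from two ionone-type ring ketones, an enynol and the C10 dialdehyde by one Sonogashira coupling and two Horner–Wadsworth–Emmons olefinations.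

Key step: step 9

Assumption: short-lived metalated forms (lithium enolates, phosphonate carbanions, the lithium acetylide, the lithium aluminate of 12) are treated as activated states of the numbered compounds and are not numbered; 3 and 7 are taken as purchasable fine chemicals.

Step 1
Reactants: 1 2,2,6-trimethylcyclohexan-1-one (racemic)
Product: 2 2,6,6-trimethylcyclohex-1-en-1-yl trifluoromethanesulfonate
Conditions: LDA, THF, −78 °C; PhNTf2, −78 °C → rt
Reagents that add atoms: N-phenylbis(trifluoromethanesulfonimide), O=S(=O)(N(c1ccccc1)S(=O)(=O)C(F)(F)F)C(F)(F)F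
Why: Only C6 of 1 is enolizable, so deprotonation gives a single tetrasubstituted enolate that is O-sulfonylated (enol triflate formation), and the stereocentre of racemic 1 is erased.

Step 2
Reactants: 2 2,6,6-trimethylcyclohex-1-en-1-yl trifluoromethanesulfonate; 3 (E)-3-methylpent-2-en-4-yn-1-ol
Product: 4 (E)-3-methyl-5-(2,6,6-trimethylcyclohex-1-en-1-yl)pent-2-en-4-yn-1-ol
Conditions: Pd(PPh3)4 (cat.), CuI (cat.), i-Pr2NH, DMF, rt → 40 °C
Reagents that add atoms: none
Why: Sonogashira coupling of the alkenyl triflate with the terminal alkyne forms the C6–C7 bond under mild amine conditions that leave the (E)-double bond of 3 untouched.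

Step 3
Reactants: 4 (E)-3-methyl-5-(2,6,6-trimethylcyclohex-1-en-1-yl)pent-2-en-4-yn-1-ol
Product: 6 diethyl [(E)-3-methyl-5-(2,6,6-trimethylcyclohex-1-en-1-yl)pent-2-en-4-yn-1-yl]phosphonate, via allylic bromide 5 (not isolated)
Conditions: PBr3 (0.4 equiv), Et2O, −10 °C; cold NaHCO3 wash, crude bromide used at once; P(OEt)3, toluene, 90 °C, dark
Reagents that add atoms: phosphorus tribromide, BrP(Br)Br (Br remains in 5 only); triethyl phosphite, CCOP(OCC)OCC
Why: SN2 bromination of the primary allylic alcohol followed by a Michaelis–Arbuzov reaction at the same primary carbon should keep the 9E geometry as long as the bromide is kept cold and not stored.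

Step 4
Reactants: 6 diethyl [(E)-3-methyl-5-(2,6,6-trimethylcyclohex-1-en-1-yl)pent-2-en-4-yn-1-yl]phosphonate; 7 (2E,4E,6E)-2,7-dimethylocta-2,4,6-trienedial
Product: 8 (2E,4E,6E,8E,10E)-2,7,11-trimethyl-13-(2,6,6-trimethylcyclohex-1-en-1-yl)trideca-2,4,6,8,10-pentaen-12-ynal
Conditions: NaHMDS, THF, −78 °C; cannulated into 7 (3 equiv), THF, −78 → 0 °C, dark; excess 7 recovered
Reagents that add atoms: none
Why: The Horner–Wadsworth–Emmons reaction of an allylic phosphonate anion is E-selective for the new C11=C12 bond, and inverse addition to excess dialdehyde, together with the lower electrophilicity of the longer polyenal product, should favour mono-olefination.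

Step 5
Reactants: 9 4-(2,6,6-trimethylcyclohex-1-en-1-yl)butan-2-one (dihydro-β-ionone)
Product: 11 2-(but-3-yn-1-yl)-1,3,3-trimethylcyclohex-1-ene, via enol phosphate 10 (not isolated)
Conditions: LDA (1.05 equiv), THF, −78 °C; ClP(O)(OEt)2, −78 °C → rt; LDA (2.3 equiv), −78 °C → rt; aq. NH4Cl
Reagents that add atoms: diethyl chlorophosphate, CCOP(=O)(Cl)OCC (its atoms remain in 10 only)
Why: Kinetic enolization at the methyl group, O-phosphorylation and base-induced elimination of diethyl phosphate (methyl ketone to terminal alkyne via the enol phosphate) should give the acetylene without touching the ring alkene.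

Step 6
Reactants: 11 2-(but-3-yn-1-yl)-1,3,3-trimethylcyclohex-1-ene
Product: 13 (E)-3-methyl-5-(2,6,6-trimethylcyclohex-1-en-1-yl)pent-2-en-1-ol, via alkenylalane 12 (not isolated)
Conditions: Me3Al (2 equiv), Cp2ZrCl2 (0.25 equiv), CH2Cl2, 0 °C → rt; volatiles removed; n-BuLi, hexane–THF, −78 → 0 °C; (CH2O)n, rt; aq. Rochelle salt
Reagents that add atoms: trimethylaluminium, C[Al](C)C; formaldehyde (as paraformaldehyde), C=O
Why: Zirconium-catalysed carboalumination (Negishi) adds CH3 and Al syn across the terminal alkyne with CH3 on the internal carbon, which fixes the 9'E geometry, and the derived aluminate is hydroxymethylated with retention.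

Step 7
Reactants: 13 (E)-3-methyl-5-(2,6,6-trimethylcyclohex-1-en-1-yl)pent-2-en-1-ol
Product: 15 diethyl [(E)-3-methyl-5-(2,6,6-trimethylcyclohex-1-en-1-yl)pent-2-en-1-yl]phosphonate, via allylic bromide 14 (not isolated)
Conditions: PBr3 (0.4 equiv), Et2O, −10 °C; cold NaHCO3 wash, crude bromide used at once; P(OEt)3, toluene, 90 °C
Reagents that add atoms: phosphorus tribromide, BrP(Br)Br (Br remains in 14 only); triethyl phosphite, CCOP(OCC)OCC
Why: The same SN2 bromination and Michaelis–Arbuzov sequence as in step 3 should proceed at the primary carbon of this geranyl-type system without E/Z scrambling.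

Step 8
Reactants: 15 diethyl [(E)-3-methyl-5-(2,6,6-trimethylcyclohex-1-en-1-yl)pent-2-en-1-yl]phosphonate; 8 (2E,4E,6E,8E,10E)-2,7,11-trimethyl-13-(2,6,6-trimethylcyclohex-1-en-1-yl)trideca-2,4,6,8,10-pentaen-12-ynal
Product: 16 (all-E)-7,8-didehydro-7',8'-dihydro-β,β-carotene
Conditions: 15 (1.3 equiv), n-BuLi, THF–DMPU, −78 °C; 8, −78 °C → rt, dark, no iodine; crystallization
Reagents that add atoms: none
Why: Horner–Wadsworth–Emmons olefination with the allylic phosphonate anion should form C11'=C12' mainly E and join the two halves without equilibrating conditions, which matters because the acetylenic 9E bond must not be isomerized.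

Step 9
Reactants: 16 (all-E)-7,8-didehydro-7',8'-dihydro-β,β-carotene
Product: 17 (3R,3'R,all-E)-7,8-didehydro-7',8'-dihydro-β,β-carotene-3,3'-diol
Conditions: recombinant β-carotene 3,3'-hydroxylase (chosen by screening to deliver the 3R,3'R diol; E. coli membrane fraction), ferredoxin, ferredoxin–NADP+ reductase, NADP+ (cat.), D-glucose/glucose dehydrogenase, Fe(II)/ascorbate, catalase, air (O2), 16 as phosphatidylcholine/Tween 80 dispersion, Tris·HCl pH 7.8, 30 °C, dark
Reagents that add atoms: dioxygen, O=O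
Why: The membrane-bound non-heme diiron hydroxylase (fatty-acid-hydroxylase superfamily) activates O2 at its reduced diiron centre with electrons relayed from NADPH through ferredoxin, abstracts a hydrogen atom from the ring C3 methylene held over the metal site and returns OH by rebound with retention, then repeats the cycle on the second ring. The closest known reaction is the conversion of β-carotene into (3R,3'R)-zeaxanthin by the same enzyme class, which also hydroxylates 7,8-dihydro-β rings and 4-oxo-β rings at C3. No ring is closed. Both new stereocentres, C3 and C3', are set by the chiral active site alone (catalyst control on an achiral substrate), each prochiral CH2 being oxidized on the face that gives the R alcohol. The step needs site selectivity for C3/C3' over the allylic C4/C4', C7' and C8' methylenes and over the polyene and alkyne π-bonds, which the enzyme should secure by binding the 1,1,5-trimethylcyclohex-5-ene ring itself, a motif present unchanged at both ends of 16. The 7,8-triple bond alters only the exit vector of the chain, but acceptance of that ring is untested and is the main risk; if it reacts more slowly, the mono-ol can be resubmitted.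

**Compound list**

1 | 2,2,6-trimethylcyclohexan-1-one (racemic) | CC1CCCC(C)(C)C1=O | starting material
2 | 2,6,6-trimethylcyclohex-1-en-1-yl trifluoromethanesulfonate | CC1=C(OS(=O)(=O)C(F)(F)F)C(C)(C)CCC1 | intermediate
3 | (E)-3-methylpent-2-en-4-yn-1-ol | C#C/C(C)=C/CO | starting material
4 | (E)-3-methyl-5-(2,6,6-trimethylcyclohex-1-en-1-yl)pent-2-en-4-yn-1-ol | CC1=C(C#C/C(C)=C/CO)C(C)(C)CCC1 | intermediate
5 | 2-[(E)-5-bromo-3-methylpent-3-en-1-yn-1-yl]-1,3,3-trimethylcyclohex-1-ene | CC1=C(C#C/C(C)=C/CBr)C(C)(C)CCC1 | intermediate (not isolated)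
6 | diethyl [(E)-3-methyl-5-(2,6,6-trimethylcyclohex-1-en-1-yl)pent-2-en-4-yn-1-yl]phosphonate | CC1=C(C#C/C(C)=C/CP(=O)(OCC)OCC)C(C)(C)CCC1 | intermediate
7 | (2E,4E,6E)-2,7-dimethylocta-2,4,6-trienedial | O=C/C(C)=C/C=C/C=C(C)/C=O | starting material
8 | (2E,4E,6E,8E,10E)-2,7,11-trimethyl-13-(2,6,6-trimethylcyclohex-1-en-1-yl)trideca-2,4,6,8,10-pentaen-12-ynal (7,8-didehydro-12'-apo-β-caroten-12'-al) | CC1=C(C#C/C(C)=C/C=C/C(C)=C/C=C/C=C(C)/C=O)C(C)(C)CCC1 | intermediate
9 | 4-(2,6,6-trimethylcyclohex-1-en-1-yl)butan-2-one (dihydro-β-ionone) | CC(=O)CCC1=C(C)CCCC1(C)C | starting material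
10 | diethyl 4-(2,6,6-trimethylcyclohex-1-en-1-yl)but-1-en-2-yl phosphate | C=C(CCC1=C(C)CCCC1(C)C)OP(=O)(OCC)OCC | intermediate (not isolated)
11 | 2-(but-3-yn-1-yl)-1,3,3-trimethylcyclohex-1-ene | C#CCCC1=C(C)CCCC1(C)C | intermediate
12 | dimethyl[(E)-2-methyl-4-(2,6,6-trimethylcyclohex-1-en-1-yl)but-1-en-1-yl]alumane | C[Al](C)/C=C(\C)CCC1=C(C)CCCC1(C)C | intermediate (not isolated)
13 | (E)-3-methyl-5-(2,6,6-trimethylcyclohex-1-en-1-yl)pent-2-en-1-ol | OC/C=C(\C)CCC1=C(C)CCCC1(C)C | intermediate
14 | 2-[(E)-5-bromo-3-methylpent-3-en-1-yl]-1,3,3-trimethylcyclohex-1-ene | BrC/C=C(\C)CCC1=C(C)CCCC1(C)C | intermediate (not isolated)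
15 | diethyl [(E)-3-methyl-5-(2,6,6-trimethylcyclohex-1-en-1-yl)pent-2-en-1-yl]phosphonate | CCOP(=O)(OCC)C/C=C(\C)CCC1=C(C)CCCC1(C)C | intermediate
16 | (all-E)-7,8-didehydro-7',8'-dihydro-β,β-carotene | CC1=C(C#C/C(C)=C/C=C/C(C)=C/C=C/C=C(C)/C=C/C=C(\C)CCC2=C(C)CCCC2(C)C)C(C)(C)CCC1 | intermediate
17 | (3R,3'R,all-E)-7,8-didehydro-7',8'-dihydro-β,β-carotene-3,3'-diol | CC1=C(C#C/C(C)=C/C=C/C(C)=C/C=C/C=C(C)/C=C/C=C(\C)CCC2=C(C)C[C@@H](O)CC2(C)C)C(C)(C)C[C@H](O)C1 | target

**Count.** Total: 9 steps. Longest linear sequence: 6 steps (1 → 2 → 3 → 4 → 8 → 9).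

**Steps most likely to fail**

1. Step 9. The hydroxylase may not turn over the acetylenic ring, may stop at a mono-ol, or may receive too little of the very lipophilic substrate at the membrane. The fallback carries the hydroxyl groups through from the chiral pool by known chemistry; it sets out from 3 and 7 and returns at 17. (4R,6R)-4-Hydroxy-2,2,6-trimethylcyclohexanone F1 (actinol, purchased) would be silylated (TBSCl, imidazole, DMF) to silyl ether ketone F2 and converted (LDA, PhNTf2, THF) into enol triflate F3. Sonogashira coupling of F3 with 3 should give enynol F4, which would be taken through allylic bromide F5 (PBr3) and an Arbuzov reaction to phosphonate F6; olefination of excess 7 with F6 should give C25 aldehyde F7. For the other half, Sonogashira coupling of F3 with but-3-yn-2-ol should give propargylic alcohol F8. Hydrogenation of the triple bond (H2, Pd/C, EtOAc; the tetrasubstituted ring alkene is inert) would give saturated alcohol F9, and Dess–Martin oxidation the ketone F10. Olefination of F10 with triethyl phosphonoacetate (NaH, THF) should give (E)-enoate F11 after chromatographic removal of the Z isomer. DIBAL-H reduction would give allylic alcohol F12, and PBr3 then P(OEt)3 would lead through allylic bromide F13 to phosphonate F14. Olefination of F7 with the anion of F14 should give bis-silyl ether F15, and TBAF in THF would release 17.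

2. Step 8. Geometric integrity may erode (11'Z formation, scrambling of the 9'E bond in the allyl anion), or γ-attack and slow elimination may occur with the weakly stabilised phosphonate. The fallback forms the C10'–C11' single bond instead, with both neighbouring double bonds fixed beforehand; it sets out from 8 and 11 and returns at 16. Takai iodo-olefination of 8 (CHI3, CrCl2, THF, 0 °C) should give (E)-polyenyl iodide F16. Alkenylalane 12, generated from 11 exactly as in the first half of step 6, would then be coupled with F16 (Pd(PPh3)4 cat., ZnCl2, THF, rt; Negishi alkenyl–alkenyl coupling) to give 16.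

3. Step 4. The symmetrical dialdehyde may be olefinated at both ends, or the mono-adduct may be hard to separate from recovered 7. The fallback uses a desymmetrised linchpin; it sets out from 7 and 6 and returns at 8. Monoacetalisation of 7 with 2,2-dimethylpropane-1,3-diol (PPTS, toluene; diacetal and 7 are recycled at this cheap stage) should give mono-acetal F17. Olefination with the anion of 6 would give C25 acetal F18, and mild hydrolysis (aq. oxalic acid, acetone) would return 8.

**Further compounds**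

F1 | step 9 | (4R,6R)-4-hydroxy-2,2,6-trimethylcyclohexan-1-one | O=C1[C@H](C)C[C@@H](O)CC1(C)C
F2 | step 9 | (4R,6R)-4-(tert-butyldimethylsilyloxy)-2,2,6-trimethylcyclohexan-1-one | O=C1[C@H](C)C[C@@H](O[Si](C)(C)C(C)(C)C)CC1(C)C
F3 | step 9 | (4R)-4-(tert-butyldimethylsilyloxy)-2,6,6-trimethylcyclohex-1-en-1-yl trifluoromethanesulfonate | CC1=C(OS(=O)(=O)C(F)(F)F)C(C)(C)C[C@H](O[Si](C)(C)C(C)(C)C)C1
F4 | step 9 | (E)-5-[(4R)-4-(tert-butyldimethylsilyloxy)-2,6,6-trimethylcyclohex-1-en-1-yl]-3-methylpent-2-en-4-yn-1-ol | CC1=C(C#C/C(C)=C/CO)C(C)(C)C[C@H](O[Si](C)(C)C(C)(C)C)C1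
F5 | step 9 | [(1R)-4-[(E)-5-bromo-3-methylpent-3-en-1-yn-1-yl]-3,5,5-trimethylcyclohex-3-en-1-yl]oxy(tert-butyl)dimethylsilane | CC1=C(C#C/C(C)=C/CBr)C(C)(C)C[C@H](O[Si](C)(C)C(C)(C)C)C1
F6 | step 9 | diethyl [(E)-5-[(4R)-4-(tert-butyldimethylsilyloxy)-2,6,6-trimethylcyclohex-1-en-1-yl]-3-methylpent-2-en-4-yn-1-yl]phosphonate | CC1=C(C#C/C(C)=C/CP(=O)(OCC)OCC)C(C)(C)C[C@H](O[Si](C)(C)C(C)(C)C)C1
F7 | step 9 | (2E,4E,6E,8E,10E)-13-[(4R)-4-(tert-butyldimethylsilyloxy)-2,6,6-trimethylcyclohex-1-en-1-yl]-2,7,11-trimethyltrideca-2,4,6,8,10-pentaen-12-ynal | CC1=C(C#C/C(C)=C/C=C/C(C)=C/C=C/C=C(C)/C=O)C(C)(C)C[C@H](O[Si](C)(C)C(C)(C)C)C1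
F8 | step 9 | 4-[(4R)-4-(tert-butyldimethylsilyloxy)-2,6,6-trimethylcyclohex-1-en-1-yl]but-3-yn-2-ol (carbinol epimers) | CC(O)C#CC1=C(C)C[C@@H](O[Si](C)(C)C(C)(C)C)CC1(C)C
F9 | step 9 | 4-[(4R)-4-(tert-butyldimethylsilyloxy)-2,6,6-trimethylcyclohex-1-en-1-yl]butan-2-ol (carbinol epimers) | CC(O)CCC1=C(C)C[C@@H](O[Si](C)(C)C(C)(C)C)CC1(C)C
F10 | step 9 | 4-[(4R)-4-(tert-butyldimethylsilyloxy)-2,6,6-trimethylcyclohex-1-en-1-yl]butan-2-one | CC(=O)CCC1=C(C)C[C@@H](O[Si](C)(C)C(C)(C)C)CC1(C)C
F11 | step 9 | ethyl (E)-5-[(4R)-4-(tert-butyldimethylsilyloxy)-2,6,6-trimethylcyclohex-1-en-1-yl]-3-methylpent-2-enoate | CCOC(=O)/C=C(\C)CCC1=C(C)C[C@@H](O[Si](C)(C)C(C)(C)C)CC1(C)C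
F12 | step 9 | (E)-5-[(4R)-4-(tert-butyldimethylsilyloxy)-2,6,6-trimethylcyclohex-1-en-1-yl]-3-methylpent-2-en-1-ol | OC/C=C(\C)CCC1=C(C)C[C@@H](O[Si](C)(C)C(C)(C)C)CC1(C)C
F13 | step 9 | [(1R)-4-[(E)-5-bromo-3-methylpent-3-en-1-yl]-3,5,5-trimethylcyclohex-3-en-1-yl]oxy(tert-butyl)dimethylsilane | BrC/C=C(\C)CCC1=C(C)C[C@@H](O[Si](C)(C)C(C)(C)C)CC1(C)C
F14 | step 9 | diethyl [(E)-5-[(4R)-4-(tert-butyldimethylsilyloxy)-2,6,6-trimethylcyclohex-1-en-1-yl]-3-methylpent-2-en-1-yl]phosphonate | CCOP(=O)(OCC)C/C=C(\C)CCC1=C(C)C[C@@H](O[Si](C)(C)C(C)(C)C)CC1(C)C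
F15 | step 9 | (3R,3'R,all-E)-3,3'-bis(tert-butyldimethylsilyloxy)-7,8-didehydro-7',8'-dihydro-β,β-carotene | CC1=C(C#C/C(C)=C/C=C/C(C)=C/C=C/C=C(C)/C=C/C=C(\C)CCC2=C(C)C[C@@H](O[Si](C)(C)C(C)(C)C)CC2(C)C)C(C)(C)C[C@H](O[Si](C)(C)C(C)(C)C)C1
F16 | step 8 | 2-[(3E,5E,7E,9E,11E,13E)-14-iodo-3,7,12-trimethyltetradeca-3,5,7,9,11,13-hexaen-1-yn-1-yl]-1,3,3-trimethylcyclohex-1-ene | CC1=C(C#C/C(C)=C/C=C/C(C)=C/C=C/C=C(C)/C=C/I)C(C)(C)CCC1
F17 | step 4 | (2E,4E,6E)-7-(5,5-dimethyl-1,3-dioxan-2-yl)-2-methylocta-2,4,6-trienal | O=C/C(C)=C/C=C/C=C(C)/C1OCC(C)(C)CO1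
F18 | step 4 | 5,5-dimethyl-2-[(2E,4E,6E,8E,10E)-7,11-dimethyl-13-(2,6,6-trimethylcyclohex-1-en-1-yl)trideca-2,4,6,8,10-pentaen-12-yn-2-yl]-1,3-dioxane | CC1=C(C#C/C(C)=C/C=C/C(C)=C/C=C/C=C(C)/C2OCC(C)(C)CO2)C(C)(C)CCC1
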